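**Retrosynthetic overview**
1. Target 36 ← global desilylation ← methylation of an alkenyl triflate; the side-chain stereocentre on the seven-membered ring comes from hydrogenation of an exocyclic enone made by aldol union of a hydroazulenone enolate (left half, 11) with a perhydrobenzoxepine acetaldehyde (right half, 27).
2. Left half: the cyclopentane comes from cyclopentenone; a six-membered ring is fused on by a catalytic asymmetric Diels–Alder reaction and then enlarged to the seven-membered ring by a one-carbon ring expansion (silyloxycyclopropane, FeCl3), which delivers the 3-methylcycloheptenone needed for gem-dimethylation and regiodefined enolate formation.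
3. Right half: the cyclohexane is 2-methylcyclohex-2-enone (CBS reduction, allylic oxidation); the quaternary centre is set by cuprate addition anti to a silyloxy group; the oxepane is closed last by a silyl-relay 7-endo epoxide opening; the tertiary carbinol comes from equatorial methyl addition.
4. Ring order: cyclopentane (bought) → six-membered carbocycle → seven-membered carbocycle; cyclohexane (bought) → oxepane; the two bicycles are joined through the two-carbon bridge.

Assumption: the antipodes named for the chiral catalysts (oxazaborolidinium, CBS, Shi ketone) follow the published selectivity models; if a sense of induction proves opposite, the mirror-image catalyst is used.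

**Route**

Step 1
Reactants: 1 pent-1-en-3-one
Product: 2 (Z)-tert-butyldimethyl(penta-1,3-dien-3-yloxy)silane
Conditions: TBSOTf, Et3N, Et2O, 0 °C
Reagents that add atoms: tert-butyldimethylsilyl triflate, CC(C)(C)[Si](C)(C)OS(=O)(=O)C(F)(F)F
Why: Soft enolisation and O-silylation of the ethyl ketone (silyl enol ether formation) gives the (Z)-2-silyloxy diene, whose methyl sits on the outside of the s-cis diene.

Step 2
Reactants: 2 (Z)-tert-butyldimethyl(penta-1,3-dien-3-yloxy)silane; 3 cyclopent-2-en-1-one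
Product: 4 (3aR,4S,7aS)-5-[(tert-butyldimethylsilyl)oxy]-4-methyl-2,3,3a,4,7,7a-hexahydro-1H-inden-1-one
Conditions: (S)-o-tolyl-oxazaborolidinium triflimide (Corey catalyst, 20 mol %), CH2Cl2, −78 → −40 °C
Reagents that add atoms: none
Why: Catalytic enantioselective Diels–Alder reaction in which the nucleophilic CHMe terminus bonds to the enone β-carbon, suprafacial addition gives the cis ring fusion, the endo transition state puts the methyl cis to the cyclopentane bonds, and the catalyst fixes the absolute configuration of C3a and C7a.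

Step 3
Reactants: 4 Diels–Alder adduct
Product: 6 (3aS,4S,7aS)-4-methyl-1-methylideneoctahydro-5H-inden-5-one, via exo-methylene silyl enol ether 5 (not isolated)
Conditions: Cp2TiMe2, toluene, 70 °C; then Bu4NF, AcOH, THF, 0 °C
Reagents that add atoms: dimethyltitanocene, C[Ti](C)(C1C=CC=C1)C1C=CC=C1
Why: Non-basic Petasis methylenation converts the epimerisable cyclopentanone into the exocyclic alkene without touching the ring-fusion centre, and buffered fluoride then unmasks the cyclohexanone from the silyl enol ether (no new stereocentre).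

Step 4
Reactants: 6 keto alkene
Product: 7 (1S,3aS,4S,7aS)-1-hydroxy-1,4-dimethyloctahydro-5H-inden-5-one
Conditions: Co(acac)2 (20 mol %), PhSiH3, O2 (1 atm), THF, rt; then PPh3
Reagents that add atoms: dioxygen, O=O
Why: Mukaiyama hydration (metal-hydride hydrogen-atom transfer) gives the tertiary radical at C1, which is trapped by O2 on the convex face of the cis-fused bicycle, so the new hydroxyl is cis to the ring-fusion hydrogens (1S) and the methyl is concave.

Step 5
Reactants: 7 hydroxy ketone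
Product: 8 (1S,3aS,7aS)-1,4-dimethyl-1,5-bis[(triethylsilyl)oxy]-2,3,3a,6,7,7a-hexahydro-1H-indene
Conditions: Et3SiCl, NaI, Et3N, MeCN, 40 °C
Reagents that add atoms: chlorotriethylsilane, CC[Si](Cl)(CC)CC
Why: Equilibrating silylation with Et3SiI formed in the flask gives the more substituted (thermodynamic) silyl enol ether toward the methyl-bearing carbon and caps the tertiary alcohol in the same operation (the C4 centre is erased, no new one is made).

Step 6
Reactants: 8 bis-silyl ether
Product: 9 (1S,3aS,7aS)-1,4-dimethyl-1,5-bis[(triethylsilyl)oxy]-4,5-methanooctahydro-1H-indene (cyclopropane on the face of the ring-fusion hydrogens)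
Conditions: Et2Zn, CH2I2, CH2Cl2, 0 °C → rt
Reagents that add atoms: diiodomethane, ICI
Why: Furukawa-modified Simmons–Smith cyclopropanation of the electron-rich tetrasubstituted enol ether from its less hindered face (the two new centres are erased in step 7).

Step 7
Reactants: 9 silyloxycyclopropane
Product: 11 (1S,3aS,8aS)-1,4-dimethyl-1-[(triethylsilyl)oxy]-2,3,3a,7,8,8a-hexahydroazulen-6(1H)-one, via chloro ketone 10 (not isolated)
Conditions: FeCl3, DMF, 0 °C → rt; then NaOAc, MeOH, reflux
Reagents that add atoms: none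
Why: Saegusa–Ito one-carbon ring expansion, in which FeCl3 oxidises the silyloxycyclopropane to an alkoxy radical whose β-scission of the internal bond (to the tertiary ring-expanded radical) turns the six- into the seven-membered ring, and chlorine transfer followed by E1cB loss of HCl gives the 3-methylcycloheptenone without touching C1, C3a or C8a.

Step 8
Reactants: 12 2-methylcyclohex-2-en-1-one
Product: 13 (S)-2-methylcyclohex-2-en-1-ol
Conditions: (R)-Me-CBS oxazaborolidine (10 mol %), BH3·SMe2, THF, −20 °C; aqueous work-up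
Reagents that add atoms: none
Why: Corey–Bakshi–Shibata reduction, with the alkenyl branch acting as the large group so that hydride is delivered to give the (S)-allylic alcohol.

Step 9
Reactants: 13 (S)-2-methylcyclohex-2-en-1-ol
Product: 14 (S)-tert-butyldimethyl[(2-methylcyclohex-2-en-1-yl)oxy]silane
Conditions: TBSCl, imidazole, DMF, rt
Reagents that add atoms: tert-butyldimethylsilyl chloride, CC(C)(C)[Si](C)(C)Cl
Why: Standard O-silylation (no new stereocentre); the bulky silyloxy group later steers the cuprate addition.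

Step 10
Reactants: 14 allylic silyl ether
Product: 15 (S)-4-[(tert-butyldimethylsilyl)oxy]-3-methylcyclohex-2-en-1-one
Conditions: Rh2(cap)4 (dirhodium tetrakis(caprolactamate), 1 mol %), t-BuOOH (70 % aq.), K2CO3, CH2Cl2, rt
Reagents that add atoms: tert-butyl hydroperoxide, CC(C)(C)OO
Why: Doyle allylic C–H oxidation at the ring methylene next to the alkene CH (the carbinol C–H is shielded by the silyl group) gives the γ-silyloxy enone without touching the stereocentre.

Step 11
Reactants: 15 γ-silyloxy enone; 16 5-bromo-2-methylpent-2-ene; 17 allyl bromide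
Product: 21 (3S,4S)-2-allyl-4-[(tert-butyldimethylsilyl)oxy]-3-methyl-3-(4-methylpent-3-en-1-yl)cyclohexan-1-one (C2 epimers), via homoprenyl Grignard reagent 18 (not isolated), via TMS enol ether 19 (not isolated), via lithium enolate 20 (not isolated)
Conditions: 16, Mg, THF; CuBr·SMe2 (10 mol %), TMSCl, HMPA, THF, −78 °C, then 15; then MeLi, THF, 0 °C; then 17, HMPA, −78 → 0 °C
Reagents that add atoms: none
Why: Copper-catalysed conjugate addition of the Grignard reagent anti to the γ-silyloxy group sets the quaternary centre (chain trans to OTBS), and the regiodefined enolate released with MeLi is C-allylated (the C2 epimers are equilibrated in step 13).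

Step 12
Reactants: 21 allylated ketone
Product: 22 (3S,4S)-2-allyl-4-[(tert-butyldimethylsilyl)oxy]-3-{2-[(2S)-3,3-dimethyloxiran-2-yl]ethyl}-3-methylcyclohexan-1-one (C2 epimers)
Conditions: ent-Shi ketone (L-fructose-derived, 30 mol %), Oxone (KHSO5), K2CO3, Bu4NHSO4, MeCN/dimethoxymethane/aq. buffer (pH 10.5), 0 °C
Reagents that add atoms: potassium peroxymonosulfate, [K+].[O-]S(=O)(=O)OO
Why: Shi asymmetric epoxidation (chiral dioxirane) oxidises only the electron-rich trisubstituted alkene and sets the epoxide CH carbon as S under catalyst control.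

Step 13
Reactants: 22 epoxy silyl ether
Product: 24 (3S,5aS,6S,9aS)-6-allyl-3-[(tert-butyldimethylsilyl)oxy]-2,2,5a-trimethyloctahydro-1-benzoxepin-7(2H)-one (trans-fused), via C6-epimeric oxepane ketone mixture 23 (not isolated)
Conditions: TBSOTf (10 mol %), 2,6-di-tert-butyl-4-methylpyridine (20 mol %), CH2Cl2, −78 → −40 °C; then K2CO3, MeOH, rt
Reagents that add atoms: none
Why: Proposed new method: silyl-cation-catalysed, silyl-ether-terminated 7-endo epoxide opening with O-to-O silyl relay, in which catalytic TBSOTf silylates the epoxide oxygen, the weakly nucleophilic ring-carbinol OTBS oxygen attacks the SN1-like tertiary CMe2 terminus through a loose transition state, and the resulting silyloxonium ion hands its TBS cation to the next epoxide, so that C3 keeps its oxygen and S configuration and ends as the TBS ether, C9a keeps its configuration and the fusion is trans, after which K2CO3/MeOH equilibrates C6 to the equatorial allyl epimer; the closest known reaction type is the McDonald TMSOTf- or BF3-promoted endo-selective oxacyclisation of trisubstituted 1,5-diepoxides, where an ether-type (epoxide) oxygen opens a Lewis-acid-activated trisubstituted epoxide at its tertiary carbon to form oxepanes.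

Step 14
Reactants: 24 oxepane ketone
Product: 26 (3S,5aS,6S,7R,9aS)-6-allyl-3-[(tert-butyldimethylsilyl)oxy]-2,2,5a,7-tetramethyl-7-[(triethylsilyl)oxy]decahydro-1-benzoxepine, via magnesium alkoxide 25 (not isolated)
Conditions: MeMgBr, CeCl3, THF, −78 °C; then Et3SiOTf, −78 → 0 °C
Reagents that add atoms: methylmagnesium bromide, C[Mg]Br; triethylsilyl triflate, CC[Si](CC)(CC)OS(=O)(=O)C(F)(F)F
Why: Cerium-assisted 1,2-addition in which the axial angular methyl (1,3 to the carbonyl) blocks axial attack, so methyl enters equatorially and gives the axial tertiary alkoxide (7R), which is silylated in the same flask.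

Step 15
Reactants: 26 terminal alkene
Product: 27 2-{(3S,5aS,6S,7R,9aS)-3-[(tert-butyldimethylsilyl)oxy]-2,2,5a,7-tetramethyl-7-[(triethylsilyl)oxy]decahydro-1-benzoxepin-6-yl}acetaldehyde
Conditions: O3, CH2Cl2, −78 °C; then PPh3
Reagents that add atoms: ozone, [O-][O+]=O
Why: Ozonolysis with reductive work-up cleaves the only alkene to the aldehyde without touching a stereocentre.

Step 16
Reactants: 11 bicyclic enone; 27 aldehyde
Product: 29 (1S,3aS,8aS)-5-{1-hydroxy-2-[benzoxepin-6-yl unit of 27]ethyl}-1,4,4-trimethyl-1-[(triethylsilyl)oxy]octahydroazulen-6(1H)-one (diastereomer mixture), via lithium enolate 28 (not isolated)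
Conditions: Me2CuLi, Et2O, −30 → 0 °C; then 27, THF, −78 °C; aq. NH4Cl
Reagents that add atoms: lithium dimethylcuprate, [Li+].C[Cu-]C
Why: Gilman conjugate addition installs the second methyl of the gem-dimethyl group and releases the regiodefined enolate next to it, which undergoes aldol addition to the aldehyde (both new centres are removed or reset in steps 17 and 18).

Step 17
Reactants: 29 aldol adduct
Product: 31 (1S,3aS,8aS)-5-{2-[benzoxepin-6-yl unit of 27]ethylidene}-1,4,4-trimethyl-1-[(triethylsilyl)oxy]octahydroazulen-6(1H)-one (alkene isomers), via mesylate 30 (not isolated)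
Conditions: MsCl, Et3N, CH2Cl2, 0 °C; then DBU, rt
Reagents that add atoms: none
Why: Mesylation and E1cB elimination (aldol condensation) give the exocyclic enone, whose alkene geometry is inconsequential.

Step 18
Reactants: 31 exocyclic enone
Product: 32 (1S,3aS,5S,8aS)-5-{2-[benzoxepin-6-yl unit of 27]ethyl}-1,4,4-trimethyl-1-[(triethylsilyl)oxy]octahydroazulen-6(1H)-one
Conditions: H2 (1 atm), Pd/C, EtOAc, rt
Reagents that add atoms: none
Why: Heterogeneous catalytic hydrogenation delivers hydrogen to the enone from the face of the ring-fusion hydrogens (the other face at C5 is 1,3-syn to the cyclopentane C3a–C3 bond), which places the side chain cis to the cyclopentane ring as in the target.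

Step 19
Reactants: 32 saturated ketone
Product: 34 (1S,3aS,5S,8aS)-5-{2-[benzoxepin-6-yl unit of 27]ethyl}-1,4,4-trimethyl-1-[(triethylsilyl)oxy]-1,2,3,3a,4,5,8,8a-octahydroazulen-6-yl trifluoromethanesulfonate, via potassium enolate 33 (not isolated)
Conditions: KHMDS, THF, −78 °C; then Comins' reagent, −78 °C
Reagents that add atoms: N-(5-chloropyridin-2-yl)bis(trifluoromethanesulfonyl)imide, O=S(=O)(N(c1ccc(Cl)cn1)S(=O)(=O)C(F)(F)F)C(F)(F)F
Why: Kinetic deprotonation occurs at the unhindered C7 methylene and not at the tertiary C5–H next to the quaternary carbon, and O-triflation of the enolate fixes the alkene at C6=C7 while leaving C5 untouched.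

Step 20
Reactants: 34 alkenyl triflate
Product: 35 tris-silyl ether of 36 (3-O-TBS, 7-O-TES on the benzoxepine, 1-O-TES on the azulene)
Conditions: MeMgBr, Fe(acac)3 (10 mol %), THF/NMP, −30 → 0 °C
Reagents that add atoms: methylmagnesium bromide, C[Mg]Br
Why: Iron-catalysed Kumada-type cross-coupling (Fürstner conditions) replaces the triflate by methyl with retention of the alkene position.

Step 21
Reactants: 35 tris-silyl ether
Product: 36 (3S,5aS,6S,7R,9aS)-6-{2-[(1S,3aS,5R,8aS)-1-hydroxy-1,4,4,6-tetramethyl-1,2,3,3a,4,5,8,8a-octahydroazulen-5-yl]ethyl}-2,2,5a,7-tetramethyldecahydro-1-benzoxepine-3,7-diol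
Conditions: Bu4NF, THF, 60 °C
Reagents that add atoms: none
Why: Fluoride-mediated global desilylation releases the three hydroxyl groups without affecting any stereocentre.

**Compound list**
1 | pent-1-en-3-one | CCC(=O)C=C | starting material
2 | (Z)-tert-butyldimethyl(penta-1,3-dien-3-yloxy)silane | C/C=C(/C=C)O[Si](C)(C)C(C)(C)C | intermediate
3 | cyclopent-2-en-1-one | O=C1C=CCC1 | starting material
4 | (3aR,4S,7aS)-5-[(tert-butyldimethylsilyl)oxy]-4-methyl-2,3,3a,4,7,7a-hexahydro-1H-inden-1-one (cis-fused) | CC(C)(C)[Si](C)(C)OC1=CC[C@H]2[C@H](CCC2=O)[C@@H]1C | intermediate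
5 | (3aS,4S,7aS)-tert-butyldimethyl[(4-methyl-1-methylidene-2,3,3a,4,7,7a-hexahydro-1H-inden-5-yl)oxy]silane | CC(C)(C)[Si](C)(C)OC1=CC[C@H]2[C@H](CCC2=C)[C@@H]1C | intermediate (not isolated)
6 | (3aS,4S,7aS)-4-methyl-1-methylideneoctahydro-5H-inden-5-one | O=C1CC[C@H]2[C@H](CCC2=C)[C@@H]1C | intermediate
7 | (1S,3aS,4S,7aS)-1-hydroxy-1,4-dimethyloctahydro-5H-inden-5-one | O=C1CC[C@H]2[C@H](CC[C@]2(C)O)[C@@H]1C | intermediate
8 | (1S,3aS,7aS)-1,4-dimethyl-1,5-bis[(triethylsilyl)oxy]-2,3,3a,6,7,7a-hexahydro-1H-indene | CC1=C(O[Si](CC)(CC)CC)CC[C@H]2[C@@H]1CC[C@]2(C)O[Si](CC)(CC)CC | intermediate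
9 | (1S,3aS,7aS)-1,4-dimethyl-1,5-bis[(triethylsilyl)oxy]-4,5-methanooctahydro-1H-indene (CH2 on the face of the ring-fusion hydrogens) | C[C@]12C[C@@]1(O[Si](CC)(CC)CC)CC[C@H]3[C@@H]2CC[C@]3(C)O[Si](CC)(CC)CC | intermediate
10 | (1S,3aS,8aS)-4-chloro-1,4-dimethyl-1-[(triethylsilyl)oxy]octahydroazulen-6(1H)-one (C4 epimers) | CC1(Cl)CC(=O)CC[C@H]2[C@@H]1CC[C@]2(C)O[Si](CC)(CC)CC | intermediate (not isolated)
11 | (1S,3aS,8aS)-1,4-dimethyl-1-[(triethylsilyl)oxy]-2,3,3a,7,8,8a-hexahydroazulen-6(1H)-one (cis-fused) | CC1=CC(=O)CC[C@H]2[C@@H]1CC[C@]2(C)O[Si](CC)(CC)CC | intermediate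
12 | 2-methylcyclohex-2-en-1-one | CC1=CCCCC1=O | starting material
13 | (S)-2-methylcyclohex-2-en-1-ol | O[C@H]1CCCC=C1C | intermediate
14 | (S)-tert-butyldimethyl[(2-methylcyclohex-2-en-1-yl)oxy]silane | CC(C)(C)[Si](C)(C)O[C@H]1CCCC=C1C | intermediate
15 | (S)-4-[(tert-butyldimethylsilyl)oxy]-3-methylcyclohex-2-en-1-one | CC(C)(C)[Si](C)(C)O[C@H]1CCC(=O)C=C1C | intermediate
16 | 5-bromo-2-methylpent-2-ene | CC(C)=CCCBr | starting material
17 | allyl bromide (3-bromoprop-1-ene) | C=CCBr | starting material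
18 | (4-methylpent-3-en-1-yl)magnesium bromide | CC(C)=CCC[Mg]Br | intermediate (not isolated)
19 | (3S,4S)-4-[(tert-butyldimethylsilyl)oxy]-3-methyl-3-(4-methylpent-3-en-1-yl)-1-[(trimethylsilyl)oxy]cyclohex-1-ene | C[Si](C)(C)OC1=C[C@](C)(CCC=C(C)C)[C@@H](O[Si](C)(C)C(C)(C)C)CC1 | intermediate (not isolated)
20 | lithium enolate corresponding to 19 | [Li]OC1=C[C@](C)(CCC=C(C)C)[C@@H](O[Si](C)(C)C(C)(C)C)CC1 | intermediate (not isolated)
21 | (3S,4S)-2-allyl-4-[(tert-butyldimethylsilyl)oxy]-3-methyl-3-(4-methylpent-3-en-1-yl)cyclohexan-1-one (C2 epimers; chain trans to OTBS) | C=CCC1[C@](C)(CCC=C(C)C)[C@@H](O[Si](C)(C)C(C)(C)C)CCC1=O | intermediate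
22 | (3S,4S)-2-allyl-4-[(tert-butyldimethylsilyl)oxy]-3-{2-[(2S)-3,3-dimethyloxiran-2-yl]ethyl}-3-methylcyclohexan-1-one (C2 epimers) | C=CCC1[C@](C)(CC[C@@H]2OC2(C)C)[C@@H](O[Si](C)(C)C(C)(C)C)CCC1=O | intermediate
23 | (3S,5aS,9aS)-6-allyl-3-[(tert-butyldimethylsilyl)oxy]-2,2,5a-trimethyloctahydro-1-benzoxepin-7(2H)-one (C6 epimers) | C=CCC1[C@]2(C)CC[C@H](O[Si](C)(C)C(C)(C)C)C(C)(C)O[C@H]2CCC1=O | intermediate (not isolated)
24 | (3S,5aS,6S,9aS)-6-allyl-3-[(tert-butyldimethylsilyl)oxy]-2,2,5a-trimethyloctahydro-1-benzoxepin-7(2H)-one (trans-fused; allyl equatorial, cis to the angular methyl) | C=CC[C@H]1[C@]2(C)CC[C@H](O[Si](C)(C)C(C)(C)C)C(C)(C)O[C@H]2CCC1=O | intermediate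
25 | bromomagnesium (3S,5aS,6S,7R,9aS)-6-allyl-3-[(tert-butyldimethylsilyl)oxy]-2,2,5a,7-tetramethyldecahydro-1-benzoxepin-7-olate | C=CC[C@H]1[C@]2(C)CC[C@H](O[Si](C)(C)C(C)(C)C)C(C)(C)O[C@H]2CC[C@@]1(C)O[Mg]Br | intermediate (not isolated)
26 | (3S,5aS,6S,7R,9aS)-6-allyl-3-[(tert-butyldimethylsilyl)oxy]-2,2,5a,7-tetramethyl-7-[(triethylsilyl)oxy]decahydro-1-benzoxepine (7-O axial, cis to the angular methyl) | C=CC[C@H]1[C@]2(C)CC[C@H](O[Si](C)(C)C(C)(C)C)C(C)(C)O[C@H]2CC[C@@]1(C)O[Si](CC)(CC)CC | intermediate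
27 | 2-{(3S,5aS,6S,7R,9aS)-3-[(tert-butyldimethylsilyl)oxy]-2,2,5a,7-tetramethyl-7-[(triethylsilyl)oxy]decahydro-1-benzoxepin-6-yl}acetaldehyde | O=CC[C@H]1[C@]2(C)CC[C@H](O[Si](C)(C)C(C)(C)C)C(C)(C)O[C@H]2CC[C@@]1(C)O[Si](CC)(CC)CC | intermediate
28 | lithium (1S,3aS,8aS)-1,4,4-trimethyl-1-[(triethylsilyl)oxy]-1,2,3,3a,4,7,8,8a-octahydroazulen-6-olate | CC1(C)C=C(O[Li])CC[C@H]2[C@@H]1CC[C@]2(C)O[Si](CC)(CC)CC | intermediate (not isolated)
29 | (1S,3aS,8aS)-5-{1-hydroxy-2-[benzoxepin-6-yl unit of 27]ethyl}-1,4,4-trimethyl-1-[(triethylsilyl)oxy]octahydroazulen-6(1H)-one (mixture at C5 and the carbinol carbon) | CC1(C)C(C(O)C[C@H]3[C@]4(C)CC[C@H](O[Si](C)(C)C(C)(C)C)C(C)(C)O[C@H]4CC[C@@]3(C)O[Si](CC)(CC)CC)C(=O)CC[C@H]2[C@@H]1CC[C@]2(C)O[Si](CC)(CC)CC | intermediate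
30 | methanesulfonate of 29 | CC1(C)C(C(OS(C)(=O)=O)C[C@H]3[C@]4(C)CC[C@H](O[Si](C)(C)C(C)(C)C)C(C)(C)O[C@H]4CC[C@@]3(C)O[Si](CC)(CC)CC)C(=O)CC[C@H]2[C@@H]1CC[C@]2(C)O[Si](CC)(CC)CC | intermediate (not isolated)
31 | (1S,3aS,8aS)-5-{2-[benzoxepin-6-yl unit of 27]ethylidene}-1,4,4-trimethyl-1-[(triethylsilyl)oxy]octahydroazulen-6(1H)-one (E/Z mixture) | CC1(C)C(=CC[C@H]3[C@]4(C)CC[C@H](O[Si](C)(C)C(C)(C)C)C(C)(C)O[C@H]4CC[C@@]3(C)O[Si](CC)(CC)CC)C(=O)CC[C@H]2[C@@H]1CC[C@]2(C)O[Si](CC)(CC)CC | intermediate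
32 | (1S,3aS,5S,8aS)-5-{2-[benzoxepin-6-yl unit of 27]ethyl}-1,4,4-trimethyl-1-[(triethylsilyl)oxy]octahydroazulen-6(1H)-one (side chain cis to the cyclopentane ring) | CC1(C)[C@H](CC[C@H]3[C@]4(C)CC[C@H](O[Si](C)(C)C(C)(C)C)C(C)(C)O[C@H]4CC[C@@]3(C)O[Si](CC)(CC)CC)C(=O)CC[C@H]2[C@@H]1CC[C@]2(C)O[Si](CC)(CC)CC | intermediate
33 | potassium enolate of 32 (C6=C7) | CC1(C)[C@H](CC[C@H]3[C@]4(C)CC[C@H](O[Si](C)(C)C(C)(C)C)C(C)(C)O[C@H]4CC[C@@]3(C)O[Si](CC)(CC)CC)C(O[K])=CC[C@H]2[C@@H]1CC[C@]2(C)O[Si](CC)(CC)CC | intermediate (not isolated)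
34 | (1S,3aS,5S,8aS)-5-{2-[benzoxepin-6-yl unit of 27]ethyl}-1,4,4-trimethyl-1-[(triethylsilyl)oxy]-1,2,3,3a,4,5,8,8a-octahydroazulen-6-yl trifluoromethanesulfonate | CC1(C)[C@H](CC[C@H]3[C@]4(C)CC[C@H](O[Si](C)(C)C(C)(C)C)C(C)(C)O[C@H]4CC[C@@]3(C)O[Si](CC)(CC)CC)C(OS(=O)(=O)C(F)(F)F)=CC[C@H]2[C@@H]1CC[C@]2(C)O[Si](CC)(CC)CC | intermediate
35 | tris-silyl ether of 36 (benzoxepine 3-O-TBS and 7-O-TES, azulene 1-O-TES) | CC1(C)[C@H](CC[C@H]3[C@]4(C)CC[C@H](O[Si](C)(C)C(C)(C)C)C(C)(C)O[C@H]4CC[C@@]3(C)O[Si](CC)(CC)CC)C(C)=CC[C@H]2[C@@H]1CC[C@]2(C)O[Si](CC)(CC)CC | intermediate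
36 | (3S,5aS,6S,7R,9aS)-6-{2-[(1S,3aS,5R,8aS)-1-hydroxy-1,4,4,6-tetramethyl-1,2,3,3a,4,5,8,8a-octahydroazulen-5-yl]ethyl}-2,2,5a,7-tetramethyldecahydro-1-benzoxepine-3,7-diol (CNP0183476.2) | CC1=CC[C@H]2[C@H](CC[C@]2(C)O)C(C)(C)[C@@H]1CC[C@H]1[C@]2(C)CC[C@H](O)C(C)(C)O[C@H]2CC[C@@]1(C)O | target

**Totals**
Total step count: 21.
Longest linear sequence: 14 steps (12 → 36: steps 8–15, then 16–21); the left half contributes 7 steps (1 → 11) before the union.

**Three steps most likely to fail, with fallbacks**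

Step 13 (the proposed new step). The silyl ether may open the epoxide in the 6-exo mode, or the epoxide may rearrange. The fallback uses known chemistry and forms the O–CMe2 bond by a reaction that has no regiochemical alternative. It sets out from 22 and returns at 24. Homolytic epoxide opening with Cp2TiCl (from Cp2TiCl2 and Mn, THF) and β-hydride elimination from the tertiary radical give the (S)-isopropenyl carbinol, allylic alcohol F1, with the C–O bond of the stereocentre untouched. Buffered Bu4NF/AcOH removes the TBS group to give the diol F2. Co(salen)-catalysed Markovnikov hydroalkoxylation (hydrogen-atom transfer then radical–polar crossover; N-fluoro-2,4,6-trimethylpyridinium triflate, PhSiH3, PhCF3) of the 1,1-disubstituted alkene by the ring hydroxyl, followed by K2CO3/MeOH equilibration, gives the hydroxy oxepane F3. Silylation (TBSOTf, 2,6-lutidine, −78 °C) rejoins the route at 24.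

Step 16. Conjugate methylation of the β,β-disubstituted, γ-branched cycloheptenone 11 may be slow or give 1,2-addition. The fallback sets out from 11 and returns at 29. Corey–Chaykovsky cyclopropanation of 11 with dimethylsulfoxonium methylide (Me3S(O)I, NaH, DMSO) gives the cyclopropyl ketone F4. Li/NH3 reduction cleaves the exocyclic cyclopropane bond (the one overlapping with the carbonyl π system), which unmasks the gem-dimethyl group and produces the same regiodefined lithium enolate 28. This is trapped with aldehyde 27 to give 29.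

Step 18. Hydrogen may be delivered to the other face of the exocyclic enone, giving the C5 epimer. The fallback builds this centre by C–C instead of C–H bond formation, which is stereocomplementary: a carbon electrophile entering on the face that hydrogen preferred places the chain where hydrogenation had placed hydrogen. It sets out from 27 and 11 and returns at 32. NaBH4 reduction of 27 gives the primary alcohol F5, and I2/PPh3/imidazole converts it into the primary iodide F6. Enolate 28 (from 11 and Me2CuLi) is alkylated with F6 in THF/HMPA to give 32 directly.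

Further compounds
F1 | step 13 | (3S,4S)-2-allyl-4-[(tert-butyldimethylsilyl)oxy]-3-[(3S)-3-hydroxy-4-methylpent-4-en-1-yl]-3-methylcyclohexan-1-one (C2 epimers) | C=CCC1[C@](C)(CC[C@H](O)C(C)=C)[C@@H](O[Si](C)(C)C(C)(C)C)CCC1=O
F2 | step 13 | (3S,4S)-2-allyl-4-hydroxy-3-[(3S)-3-hydroxy-4-methylpent-4-en-1-yl]-3-methylcyclohexan-1-one (C2 epimers) | C=CCC1[C@](C)(CC[C@H](O)C(C)=C)[C@@H](O)CCC1=O
F3 | step 13 | (3S,5aS,6S,9aS)-6-allyl-3-hydroxy-2,2,5a-trimethyloctahydro-1-benzoxepin-7(2H)-one | C=CC[C@H]1[C@]2(C)CC[C@H](O)C(C)(C)O[C@H]2CCC1=O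
F4 | step 16 | (1S,3aS,8aS)-1,4-dimethyl-4,5-methano-1-[(triethylsilyl)oxy]octahydroazulen-6(1H)-one (cyclopropane on the face of the ring-fusion hydrogens) | C[C@]12C[C@H]1C(=O)CC[C@H]3[C@@H]2CC[C@]3(C)O[Si](CC)(CC)CC
F5 | step 18 | 2-{(3S,5aS,6S,7R,9aS)-3-[(tert-butyldimethylsilyl)oxy]-2,2,5a,7-tetramethyl-7-[(triethylsilyl)oxy]decahydro-1-benzoxepin-6-yl}ethan-1-ol | OCC[C@H]1[C@]2(C)CC[C@H](O[Si](C)(C)C(C)(C)C)C(C)(C)O[C@H]2CC[C@@]1(C)O[Si](CC)(CC)CC
F6 | step 18 | (3S,5aS,6S,7R,9aS)-3-[(tert-butyldimethylsilyl)oxy]-6-(2-iodoethyl)-2,2,5a,7-tetramethyl-7-[(triethylsilyl)oxy]decahydro-1-benzoxepine | ICC[C@H]1[C@]2(C)CC[C@H](O[Si](C)(C)C(C)(C)C)C(C)(C)O[C@H]2CC[C@@]1(C)O[Si](CC)(CC)CC
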